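A single rate constant cannot describe the green run: target stands at 2% after 25.0 s, then gains 41 percentage points between 50.0 s and 80.0 s.

the same everywhere: starting material 0.0020 M (fed, over 20 s); initiator 0.30 mM; radical scavenger 28 µM
- green: coupling partner 1.4 mM; protic impurity 0.10 mM; run made earlier; the fed solution adds 0.50 times the starting volume
- grey: coupling partner 1.4 mM; protic impurity 0.40 mM; run made earlier; the fed solution adds 0.50 times the starting volume
- flask: coupling partner 1.40 mM; protic impurity 0.200 mM; the fed solution adds 0.50 times the starting volume; time 3.0 min

- green (time / s: target / %, ended chains A / %, quenched substrate / %): 10.0: 0, 2, 2; 25.0: 2, 0, 2; 50.0: 17, 2, 3; 80.0: 58, 4, 7; 120: 72, 4, 6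
- grey (time / s: target / %, ended chains A / %, quenched substrate / %): 20.0: 1, 4, 8; 40.0: 1, 3, 13; 60.0: 40, 0, 14; 80.0: 59, 0, 18; 120: 68, 3, 17

(standard deviation of a reading: 2 percentage points)

- percentages count the starting material that a species holds: one ended chains A counts as two
- every charge counts on the volume at the start, and the solution that is fed holds the whole dose
- percentages count the whole charge, also what has not yet gone in

* amount of target in the flask at 3.0 min, in percent of the starting material charged
* amount of ended chains A in the flask at 3.0 min, in percent of the starting material charged
* amount of quenched substrate in the flask at 3.0 min, in percent of the starting material charged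
* amount of starting material in the flask at 3.0 min, in percent of the starting material charged

What do you read first? A lag phase. The lag, 37.6 s in the green run, is the time at which the straight line through the rising target meets zero.

And the grey run, with 0.40 mM of protic impurity against 0.10 mM? Its line gives 39.5 s, the same within the scatter of the readings. I therefore carry the green reading to the flask, which has the same initiator and radical scavenger as both runs.

Where does the target stop? I take the coupling partner as the limiting reagent, so the late end is c(coupling partner)/c(starting material) = 70.0%.

Join the two ends. From the lag, the straight line at the green run's slope reaches that ceiling at 88.8 s, well before 180 s. My figure for the target in the flask is therefore 70.0%.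

What is the weak spot? What the lag is made of. I suppose that radicals from the initiator consume the scavenger at a steady rate, so that the lag goes as c(radical scavenger)/c(initiator). Neither run varied that ratio, so this remains a supposition.

The forecast gave target 69% (64% to 72%), ended chains A 3% (1.5% to 5%), quenched substrate 10% (8% to 12.5%) and starting material 18% (13% to 24%). Of the starting material it said: “Since it is left over once the partner runs out, it should persist.”

The flask gives target 70.0%, ended chains A 3.96%, quenched substrate 9.41% and starting material 15.0%, each inside the forecast's range.

    initiator → 2 initiating radical (k = 0.00110 s⁻¹)
    starting material + initiating radical → chain carrier (k = 4.10 × 10⁵ M⁻¹ s⁻¹)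
    coupling partner + chain carrier → target + initiating radical (k = 1.70 × 10⁵ M⁻¹ s⁻¹)
    2 chain carrier → ended chains A (k = 1.70 × 10⁶ M⁻¹ s⁻¹)
    starting material → decomposition product (k = 3.60 × 10⁻⁵ s⁻¹)
    starting material + protic impurity → quenched substrate (k = 31.0 M⁻¹ s⁻¹)
    chain carrier + radical scavenger → ended chains B (k = 6.20 × 10⁷ M⁻¹ s⁻¹)

On this flask, a steady burn over the lag leaves 46.8% of the scavenger at 0.333 min, and the flask holds 53.4%. The neighbouring flask is charged with 7.5 × 10⁻⁵ M of initiator, so the scaled lag is 150 s, shorter than 180 s, and coupling should have begun by then. At 3.00 min that neighbouring flask still holds 3.79% of its scavenger, with target 0.626%, quenched substrate 9.98% and starting material 87.5%.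

The runs come from a simulation for an exercise; scatter was added.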